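**Plan**
- Locants: C1 lactone carbonyl, C2 (Me), C3 (OH), C4 (Me, oxane O), C5 (lactone O), C6 (Me), C7 (acyloxy), C8 (Me, oxane O), C9 the C8 methyl; O3, O5, O7 are the oxygens on those carbons.
- Cuts, in retrosynthetic order: the O7 ester; the C1–C2 bond of the δ-lactone; C4–CH3 and C4–C3 at the ketal-type carbon C4; C5–O5 and C6–CH3 on an enone lactone made from L-rhamnal, whose six carbons are C4–C9.
- Forward: the oxane ring comes from the sugar. Methyl is added at C6, oxygen at C5, then propynyl (C3, C2, C2-Me) and axial methyl at C4. The lactone ring closes last, and the side chain is then esterified onto O7.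
- Ring closure: O5 and O3 stand 1,3 across C4, which carries no hydrogen. C1 is therefore first tied to both oxygens as a cyclic enol carbonate (Boc carbonate plus gold on the alkyne) and then moved from O3 to C2, which closes the lactone ring (O5, C1, C2, C3, C4, C5).
- Stereochemistry: C7 and C8 come from L-rhamnal; C6 from cuprate addition anti to O7; C5 from enolate hydroxylation anti to the C6 methyl; C4 from axial methyl delivery to an oxocarbenium ion; C2 and C3 together from hydrogenation of the enol anti to the axial C4 methyl.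

Key step: step 11

Remark: 17 is written as its enol tautomer; compound names use ring numbering, while the Why lines use the target locants given above.

**Step 1**
Reactants: 1 3,4-di-O-acetyl-L-rhamnal
Product: 3 (5R,6S)-5-acetoxy-6-methyl-5,6-dihydro-2H-pyran-2-one, via anomeric perester 2 (not isolated)
Conditions: mCPBA, BF3·OEt2 (cat.), CH2Cl2, −20 °C
Reagents that add atoms: 3-chloroperoxybenzoic acid, OOC(=O)c1cccc(Cl)c1
Why: Peracid oxidation of a glycal ester with Ferrier-type allylic transposition: BF3 ionises the allylic C6 acetate, the peracid adds at the anomeric carbon C4 to give perester 2, and this fragments to the C4 lactone carbonyl with the double bond at C5=C6; the sugar stereocentres that become C7 and C8 are untouched.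

**Step 2**
Reactants: 3 (5R,6S)-5-acetoxy-6-methyl-5,6-dihydro-2H-pyran-2-one
Product: 4 (5R,6S)-5-hydroxy-6-methyl-5,6-dihydro-2H-pyran-2-one
Conditions: Novozym 435 (immobilised Candida antarctica lipase B), n-BuOH, t-BuOMe, 30 °C
Reagents that add atoms: none
Why: Lipase-catalysed transesterification of the secondary acetate to n-butanol runs at neutral pH, which should avoid the acid- or base-induced ring contraction of the γ-hydroxy enoate lactone to a butenolide.

**Step 3**
Reactants: 4 (5R,6S)-5-hydroxy-6-methyl-5,6-dihydro-2H-pyran-2-one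
Product: 5 (5R,6S)-5-(benzyloxy)-6-methyl-5,6-dihydro-2H-pyran-2-one
Conditions: BnOC(=NH)CCl3, TfOH (cat.), CH2Cl2/cyclohexane, 0 °C
Reagents that add atoms: benzyl 2,2,2-trichloroacetimidate, N=C(OCc1ccccc1)C(Cl)(Cl)Cl
Why: Acid-catalysed O-benzylation with the trichloroacetimidate protects O7 without the base of a halide etherification, which 4 would not tolerate.

**Step 4**
Reactants: 5 (5R,6S)-5-(benzyloxy)-6-methyl-5,6-dihydro-2H-pyran-2-one
Product: 6 (4S,5R,6S)-5-(benzyloxy)-4,6-dimethyloxan-2-one
Conditions: Me2CuLi (from MeLi, CuI), Et2O, −78 °C; then AcOH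
Reagents that add atoms: lithium dimethylcuprate, [Li+].C[Cu-]C
Why: Conjugate addition of the Gilman cuprate to the enoate lactone; the methyl group should enter C6 anti to the adjacent C7 benzyloxy group, which sets C6 trans to O7.

**Step 5**
Reactants: 6 (4S,5R,6S)-5-(benzyloxy)-4,6-dimethyloxan-2-one
Product: 8 (3S,4S,5R,6S)-5-(benzyloxy)-3-hydroxy-4,6-dimethyloxan-2-one, via potassium enolate 7 (not isolated)
Conditions: KN(SiMe3)2, THF, −78 °C; 2-(benzenesulfonyl)-3-phenyloxaziridine, −78 °C; then AcOH
Reagents that add atoms: 2-(benzenesulfonyl)-3-phenyloxaziridine, O=S(=O)(N1OC1c1ccccc1)c1ccccc1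
Why: Oxaziridine hydroxylation of the lactone enolate (Davis oxidation); the oxidant should approach C5 of enolate 7 on the face opposite the adjacent C6 methyl, which sets C5 with O5 trans to that methyl.

**Step 6**
Reactants: 8 (3S,4S,5R,6S)-5-(benzyloxy)-3-hydroxy-4,6-dimethyloxan-2-one
Product: 9 (3S,4R,5R,6S)-5-(benzyloxy)-4,6-dimethyl-3-(triethylsilyloxy)oxan-2-one
Conditions: Et3SiCl, imidazole, DMF, 0 °C to rt
Reagents that add atoms: chlorotriethylsilane, CC[Si](Cl)(CC)CC
Why: Standard silylation; the triethylsilyl ether masks O5 as a non-participating group for steps 7 and 8 and can be cleaved later without touching the benzyl ether.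

**Step 7**
Reactants: 9 (3S,4R,5R,6S)-5-(benzyloxy)-4,6-dimethyl-3-(triethylsilyloxy)oxan-2-one
Product: 10 (3S,4R,5R,6S)-5-(benzyloxy)-4,6-dimethyl-2-(prop-1-ynyl)-3-(triethylsilyloxy)oxan-2-ol (anomer mixture)
Conditions: 1-propynyllithium (from propyne, n-BuLi), THF, −78 °C; then AcOH
Reagents that add atoms: 1-propynyllithium, [Li]C#CC
Why: 1,2-Addition of a lithium acetylide to the δ-lactone stops at the hemiketal at −78 °C and brings in C3, C2 and the C2 methyl carbon; the anomeric configuration at C4 does not matter because C4 is ionised in step 8.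

**Step 8**
Reactants: 10 (3S,4R,5R,6S)-5-(benzyloxy)-4,6-dimethyl-2-(prop-1-ynyl)-3-(triethylsilyloxy)oxan-2-ol
Product: 13 (2R,3S,4S,5R,6S)-5-(benzyloxy)-2,4,6-trimethyl-2-(prop-1-ynyl)oxan-3-ol, via oxocarbenium triflate 11 (not isolated), via triethylsilyl ether 12 (not isolated)
Conditions: AlMe3, Me3SiOTf, CH2Cl2, −78 to −20 °C; then MeOH, aq. HCl, 0 °C to rt
Reagents that add atoms: trimethylaluminium, C[Al](C)C
Why: Lewis acid-mediated substitution at the ketal carbon (C-glycosylation type): Me3SiOTf ionises 10 to oxocarbenium ion 11, AlMe3 delivers methyl along the axial trajectory of the half-chair with the C5–C8 substituents equatorial (chair-like transition state, cis to O5), which sets C4 with axial methyl and equatorial propynyl, and acidic methanol then cleaves the silyl ether of 12 while the benzyl ether stays.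

**Step 9**
Reactants: 13 (2R,3S,4S,5R,6S)-5-(benzyloxy)-2,4,6-trimethyl-2-(prop-1-ynyl)oxan-3-ol
Product: 14 tert-butyl (2R,3S,4R,5R,6S)-5-(benzyloxy)-2,4,6-trimethyl-2-(prop-1-ynyl)oxan-3-yl carbonate
Conditions: Boc2O, DMAP, MeCN, rt
Reagents that add atoms: di-tert-butyl dicarbonate, CC(C)(C)OC(=O)OC(=O)OC(C)(C)C
Why: DMAP-catalysed carbonate formation at the C5 hydroxyl places on O5 the carbon that becomes C1.

**Step 10**
Reactants: 14 tert-butyl (2R,3S,4R,5R,6S)-5-(benzyloxy)-2,4,6-trimethyl-2-(prop-1-ynyl)oxan-3-yl carbonate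
Product: 15 cyclic enol carbonate (O5–C1(=O)–O3 ring with a Z ethylidene on C3, trans-fused to the oxane at C4–C5; O7 benzyl)
Conditions: Ph3PAuNTf2 (5 mol %), CH2Cl2, rt
Reagents that add atoms: none
Why: Gold-catalysed cyclisation of an alkynyl tert-butyl carbonate: the carbonate carbonyl oxygen attacks C3 of the gold-activated alkyne in a 6-exo-dig mode anti to gold, the tert-butyl group leaves as isobutene and protodeauration gives the Z enol carbonate, so oxygen is placed on C3 and C1 is tied to both O5 and O3.

**Step 11**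
Reactants: 15 cyclic enol carbonate
Product: 17 7-O-benzyl β-keto-δ-lactone as its enol (4-hydroxy-3-methyl-5,6-dihydro-2-pyranone ring fused to the oxane), via ring-opened potassium enolate 16 (not isolated)
Conditions: KOC(CH3)3 (1.2 equiv), THF, −78 to 0 °C; then aq. HCl
Reagents that add atoms: none
Why: Proposed new method: tert-butoxide adds to the carbonate carbonyl of 15 and the tetrahedral intermediate expels the best leaving group, the C2=C3 enolate, giving 16 with C1 held on O5 as a tert-butyl carbonate; the enolate carbon C2 then attacks C1 and tert-butoxide leaves, so the δ-lactone ring (O5, C1, C2, C3, C4, C5) closes by C1–C2 bond formation in a 6-(enolendo)-exo-trig mode. The closest known reaction types are the Steglich-type O-to-C carboxyl shift of enol carbonates and the Dieckmann-type Claisen cyclisation of ketone carbonates to 4-hydroxy-2-pyranones. No stereocentre is formed, since C2 and C3 are trigonal in 17 and C4–C8 are not touched. The step needs acylation at carbon C2 only and no loss of O5: C4 carries no hydrogen, so the ketone can enolise only toward C2 and the O5 carbonate cannot leave by E1cB elimination, and the fully substituted C4 holds C2 close to C1. Deprotonation of the vinylogous acid 17 by the alkoxide should make the sequence irreversible, which is why a full equivalent of base is used.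

**Step 12**
Reactants: 17 7-O-benzyl β-keto-δ-lactone (enol)
Product: 18 bicyclic diol (3-hydroxy, 7-hydroxy lactone core of the target)
Conditions: H2 (60 bar), Raney nickel (Ni), EtOH, 50 °C
Reagents that add atoms: none
Why: Heterogeneous hydrogenation of the tetrasubstituted enol, as known for 3-alkyl-4-hydroxy-5,6-dihydro-2-pyranones (these give the all-cis hydroxy lactones): both hydrogens should reach C2 and C3 from the face opposite the axial C4 methyl, which sets C2 and C3 with methyl and hydroxyl cis to each other and to the C4 methyl, and the same conditions should hydrogenolyse the benzyl ether.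

**Step 13**
Reactants: 19 methyltriphenylphosphonium bromide (2 equiv), 20 pentanoyl chloride
Product: 22 1-(triphenyl-λ5-phosphanylidene)hexan-2-one, via methylidenetriphenylphosphorane 21 (not isolated)
Conditions: n-BuLi (2 equiv), THF, 0 °C; then 20 (1 equiv), −78 °C to rt
Reagents that add atoms: none
Why: Deprotonation of the phosphonium salt gives ylide 21, and its C-acylation by the acid chloride (Wittig ylide acylation) gives the stabilised keto ylide, the second equivalent of 21 taking up the HCl.

**Step 14**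
Reactants: 22 1-(triphenyl-λ5-phosphanylidene)hexan-2-one, 23 glyoxylic acid monohydrate
Product: 24 (E)-4-oxooct-2-enoic acid
Conditions: CH2Cl2, rt
Reagents that add atoms: none
Why: Wittig olefination of glyoxylic acid with a stabilised keto ylide, which should give the E alkene.

**Step 15**
Reactants: 18 bicyclic diol, 24 (E)-4-oxooct-2-enoic acid
Product: 25 botcinin I
Conditions: DCC, DMAP (cat.), CH2Cl2, −20 to 0 °C
Reagents that add atoms: none
Why: Steglich esterification; the C7 hydroxyl, flanked by two CH(CH3) carbons, should be acylated much faster than the C3 hydroxyl, which lies between the fully substituted C4 and the C2 carrying an axial methyl, and the low temperature with catalytic DMAP guards against epimerisation at C2.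

**Compound list**
1 | 3,4-di-O-acetyl-L-rhamnal, (2S,3S,4S)-2-methyl-3,4-dihydro-2H-pyran-3,4-diyl diacetate | C[C@@H]1OC=C[C@H](OC(C)=O)[C@H]1OC(C)=O | starting material
2 | (5R,6S)-5-acetoxy-6-methyl-5,6-dihydro-2H-pyran-2-yl 3-chloroperoxybenzoate (anomer mixture) | C[C@@H]1OC(OOC(=O)c2cccc(Cl)c2)C=C[C@H]1OC(C)=O | intermediate
3 | (5R,6S)-5-acetoxy-6-methyl-5,6-dihydro-2H-pyran-2-one | C[C@@H]1OC(=O)C=C[C@H]1OC(C)=O | intermediate
4 | (5R,6S)-5-hydroxy-6-methyl-5,6-dihydro-2H-pyran-2-one | C[C@@H]1OC(=O)C=C[C@H]1O | intermediate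
5 | (5R,6S)-5-(benzyloxy)-6-methyl-5,6-dihydro-2H-pyran-2-one | C[C@@H]1OC(=O)C=C[C@H]1OCc2ccccc2 | intermediate
6 | (4S,5R,6S)-5-(benzyloxy)-4,6-dimethyloxan-2-one | C[C@@H]1OC(=O)C[C@H](C)[C@H]1OCc2ccccc2 | intermediate
7 | potassium enolate of 6 | C[C@@H]1OC([O-])=C[C@H](C)[C@H]1OCc2ccccc2.[K+] | intermediate
8 | (3S,4S,5R,6S)-5-(benzyloxy)-3-hydroxy-4,6-dimethyloxan-2-one | C[C@@H]1OC(=O)[C@@H](O)[C@H](C)[C@H]1OCc2ccccc2 | intermediate
9 | (3S,4R,5R,6S)-5-(benzyloxy)-4,6-dimethyl-3-(triethylsilyloxy)oxan-2-one | C[C@@H]1OC(=O)[C@@H](O[Si](CC)(CC)CC)[C@H](C)[C@H]1OCc2ccccc2 | intermediate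
10 | (3S,4R,5R,6S)-5-(benzyloxy)-4,6-dimethyl-2-(prop-1-ynyl)-3-(triethylsilyloxy)oxan-2-ol (anomer mixture) | C[C@@H]1OC(O)(C#CC)[C@@H](O[Si](CC)(CC)CC)[C@H](C)[C@H]1OCc2ccccc2 | intermediate
11 | oxocarbenium triflate formed from 10 by loss of the anomeric hydroxyl | C[C@@H]1[O+]=C(C#CC)[C@@H](O[Si](CC)(CC)CC)[C@H](C)[C@H]1OCc2ccccc2.[O-]S(=O)(=O)C(F)(F)F | intermediate
12 | (2R,3S,4R,5R,6S)-5-(benzyloxy)-2,4,6-trimethyl-2-(prop-1-ynyl)-3-(triethylsilyloxy)oxane | C[C@@H]1O[C@](C)(C#CC)[C@@H](O[Si](CC)(CC)CC)[C@H](C)[C@H]1OCc2ccccc2 | intermediate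
13 | (2R,3S,4S,5R,6S)-5-(benzyloxy)-2,4,6-trimethyl-2-(prop-1-ynyl)oxan-3-ol | C[C@@H]1O[C@](C)(C#CC)[C@@H](O)[C@H](C)[C@H]1OCc2ccccc2 | intermediate
14 | tert-butyl (2R,3S,4R,5R,6S)-5-(benzyloxy)-2,4,6-trimethyl-2-(prop-1-ynyl)oxan-3-yl carbonate | C[C@@H]1O[C@](C)(C#CC)[C@@H](OC(=O)OC(C)(C)C)[C@H](C)[C@H]1OCc2ccccc2 | intermediate
15 | cyclic enol carbonate: 4-[(Z)-ethylidene]-1,3-dioxan-2-one trans-fused at C4–C5 to the oxane (C4 methyl, C6 methyl, O7 benzyl, C8 methyl) | C[C@@H]1O[C@@]2(C)[C@@H](OC(=O)O/C2=C\C)[C@H](C)[C@H]1OCc3ccccc3 | intermediate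
16 | potassium Z enolate of the C3 ethyl ketone carrying the O5 tert-butyl carbonate | C[C@@H]1O[C@](C)(C(/[O-])=C/C)[C@@H](OC(=O)OC(C)(C)C)[C@H](C)[C@H]1OCc2ccccc2.[K+] | intermediate
17 | 7-O-benzyl β-keto-δ-lactone, enol form (C1 lactone, C2 methyl, C3 enol OH, fused to the oxane at C4–C5) | C[C@@H]1O[C@@]2(C)[C@@H](OC(=O)C(C)=C2O)[C@H](C)[C@H]1OCc3ccccc3 | intermediate
18 | bicyclic diol (the target without its O7 acyl group; 2R,3S,4R,5S,6R,7R,8S in target locants) | C[C@@H]1O[C@@]2(C)[C@@H](OC(=O)[C@H](C)[C@@H]2O)[C@H](C)[C@H]1O | intermediate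
19 | methyltriphenylphosphonium bromide | C[P+](c1ccccc1)(c1ccccc1)c1ccccc1.[Br-] | starting material
20 | pentanoyl chloride | CCCCC(Cl)=O | starting material
21 | methylidenetriphenylphosphorane | C=P(c1ccccc1)(c1ccccc1)c1ccccc1 | intermediate
22 | 1-(triphenyl-λ5-phosphanylidene)hexan-2-one | CCCCC(=O)C=P(c1ccccc1)(c1ccccc1)c1ccccc1 | intermediate
23 | glyoxylic acid monohydrate | OC(O)C(=O)O | starting material
24 | (E)-4-oxooct-2-enoic acid | CCCCC(=O)/C=C/C(=O)O | intermediate
25 | botcinin I | CCCCC(=O)/C=C/C(=O)O[C@@H]1[C@@H](C)[C@@H]2OC(=O)[C@H](C)[C@H](O)[C@@]2(C)O[C@H]1C | target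

**Step count**
Total: 15 steps. Longest linear sequence: 13 steps (steps 1–12 and 15).

**Steps most likely to fail**

1. Step 11 (proposed new method). The liberated enolate may be re-acylated on oxygen or quenched faster than it attacks the carbonate at carbon. Alternatively the alkoxide may strip the carbonate from O5, after which retro-aldol cleavage of the C4–C5 bond would open the oxane. Fallback with known chemistry, from 15: NaOMe (0.1 equiv) in MeOH at 0 °C should open the enol carbonate by alcoholysis to the methyl carbonate ketone F1. LiN(SiMe3)2 (2.2 equiv) in THF at −78 to 0 °C should then close the lactone by a Dieckmann-type C-acylation of the ketone enolate. The route is rejoined at 17.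

2. Step 12. The catalyst may fail to reach the tetrasubstituted enol double bond beside the quaternary C4, or hydrogen may be delivered from both faces. Fallback from 17: tert-butylamine–borane with citric acid in MeOH should reduce the keto tautomer from the face opposite the axial C4 methyl to the hydroxy lactone F2 (C3 as in the target, C2 expected epimeric, benzyl ether kept). LiN(iPr)2 (2.2 equiv) in THF at −78 °C and then PhSeBr should give the selenide F3. H2O2 with pyridine in CH2Cl2 at 0 °C should give, by selenoxide syn-elimination toward the methyl group, the α-methylene lactone F4. H2 over Pd/C in EtOAc should then saturate the exocyclic alkene from the face opposite the axial C4 methyl and cleave the benzyl ether. The route is rejoined at 18.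

3. Step 10. The carbonate oxygen may attack the distal alkyne carbon C2 (7-endo closure), or the hindered internal alkyne next to the quaternary C4 may not cyclise at all. Fallback from 13: (HMe2Si)2NH at 60 °C should give the dimethylsilyl ether F5. Pt2[(CH2=CHSiMe2)2O]3 (zerovalent platinum, cat.) in THF should give, by 5-exo-dig syn-hydrosilylation, the oxasilolane F6 with silicon on C3. H2O2, KF and KHCO3 in THF/MeOH (Tamao–Fleming oxidation) should give the β-hydroxy ethyl ketone F7. 1,1'-Carbonyldiimidazole in CH2Cl2 should give the imidazole-1-carboxylate F8. LiN(SiMe3)2 in THF at −78 to 0 °C should close the lactone by Dieckmann-type C-acylation. The route is rejoined at 17.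

**Further compounds**
F1 | step 11 | methyl carbonate of the C5 hydroxy C3 ethyl ketone (O7 benzyl) | C[C@@H]1O[C@](C)(C(=O)CC)[C@@H](OC(=O)OC)[C@H](C)[C@H]1OCc2ccccc2
F2 | step 12 | 7-O-benzyl 3-hydroxy lactone, C2 epimer | C[C@@H]1O[C@@]2(C)[C@@H](OC(=O)[C@@H](C)[C@@H]2O)[C@H](C)[C@H]1OCc3ccccc3
F3 | step 12 | 7-O-benzyl 3-hydroxy-2-methyl-2-(phenylselanyl) lactone | C[C@@H]1O[C@@]2(C)[C@@H](OC(=O)[C@@](C)([Se]c3ccccc3)[C@@H]2O)[C@H](C)[C@H]1OCc4ccccc4
F4 | step 12 | 7-O-benzyl 3-hydroxy-2-methylidene lactone | C[C@@H]1O[C@@]2(C)[C@@H](OC(=O)C(=C)[C@@H]2O)[C@H](C)[C@H]1OCc3ccccc3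
F5 | step 10 | dimethylsilyl ether of 13 | C[C@@H]1O[C@](C)(C#CC)[C@@H](O[SiH](C)C)[C@H](C)[C@H]1OCc2ccccc2
F6 | step 10 | oxasilolane with Si on C3 and an E ethylidene | C[C@@H]1O[C@@]2(C)[C@@H](O[Si](C)(C)/C2=C/C)[C@H](C)[C@H]1OCc3ccccc3
F7 | step 10 | C5 hydroxy C3 ethyl ketone (O7 benzyl) | C[C@@H]1O[C@](C)(C(=O)CC)[C@@H](O)[C@H](C)[C@H]1OCc2ccccc2
F8 | step 10 | O5 imidazole-1-carboxylate of F7 | C[C@@H]1O[C@](C)(C(=O)CC)[C@@H](OC(=O)n2ccnc2)[C@H](C)[C@H]1OCc3ccccc3
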